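I wanted to know what share of its G the winter flask turns into X by 4.6 h, and what the orders are near the midnight charge.

| setting | midnight | summer | spring | autumn | winter |
|---|---|---|---|---|---|
| G | 0.400 M | 0.160 M | 0.400 M | 1.20 M | 2.90 M |
| J | 0.600 M | 0.360 M | 0.900 M | 0.600 M | 0.600 M |
| time |  |  |  |  | 4.6 h |

| run | time / h | [X] / M |
|---|---|---|
| midnight run | 0.18 | 0.0212 |
| midnight run | 0.41 | 0.0452 |
| midnight run | 0.92 | 0.0885 |
| midnight run | 2.1 | 0.1497 |
| midnight run | 4.6 | 0.2001 |
| summer run | 0.18 | 0.0058 |
| summer run | 0.41 | 0.0119 |
| summer run | 0.92 | 0.0224 |
| summer run | 2.1 | 0.0436 |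
| summer run | 4.6 | 0.0628 |
| spring run | 0.18 | 0.0339 |
| spring run | 0.41 | 0.0696 |
| spring run | 0.92 | 0.1284 |
| spring run | 2.1 | 0.2048 |
| spring run | 4.6 | 0.2503 |
| autumn run | 0.18 | 0.0618 |
| autumn run | 0.41 | 0.1269 |
| autumn run | 0.92 | 0.2262 |
| autumn run | 2.1 | 0.3407 |
| autumn run | 4.6 | 0.3871 |

(scatter of a reading: 0.001 M)

* order of the initial rate in [J], near the charge of the midnight run, the rate being that where two percent of its G are X
* order of the initial rate in [G], near the charge of the midnight run, the rate being that where two percent of its G are X (one fixed amount of X, the same in the runs compared)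
* X in the winter run at 4.6 h, as a share of the G charged

- Overall: G + J -> X.
- Constant volume, constant temperature.
- "The second partner" is J.
- An order is taken over about fifteen percent of the charge, up and down.

My bench rule for a flask with G in excess was that J is the limiting reagent, that it decays in pseudo-first-order fashion with a time of 1/(k[G]), and that X ends near the J charge. The first midnight reading gave k = 0.491 /M/h. In the winter flask that time is 0.703 h, much shorter than 4.6 h, and the plain second-order curve leaves 0.00265 M of J at 4.6 h. The rule therefore promised nearly all of the J charge as X.

The autumn run showed where the rule stops. Its plain curve gave 0.511 M at 4.6 h, but the reading was 0.3871 M, lower. Autumn thus kept 0.757 of its curve, and this ratio of last reading to plain curve is what I call the kept share. The midnight run, with a plain curve of 0.253 M, kept 0.792. I took the autumn value, since autumn has more G than any other run with readings, and one multiplication gave my estimate for winter, 15.6 % of its G.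

The forecast gave 1.15 (1 to 1.3) for J, 0.96 (0.85 to 1.05) for G, and 16.5 % (14 % to 18.3 %) for winter, higher than my 15.6 %, holding that “high G costs something extra”.

The flask gave orders of 1.1 in J and 1.0 in G, and 15.1 % for winter, within the forecast's ranges.

    G + J → X (0.4968 /M/h)
    G + 2 J → X + J (0.05148 /M²/h)
    J → Qa (0.04428 /h)
    X → Xa (0.07200 /h)

A fit with the main steps alone left a root mean square residual of 22 times the scatter. Winter's own kept share came to 0.733. On the spring run, autumn's kept share turns a plain curve of 0.316 M at 4.6 h into 0.239 M, and the last reading there stood higher, at 0.2503 M.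

(The numbers in the tables are simulated with constants of no real substance, noise included.)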